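The plan reads the C1 methyl carbon (C20) as a former ring atom. Joining C20 to C4 and cutting C4–C4a turns ring B (C1–C4, C4a, C8a) into a 3-arylcyclopentanone. Its only stereocentre (C1) comes from an asymmetric conjugate addition. The key step exploits the benzylic CH(CH3) unit at C1 beside the free C4a–H of ring A. Rhodium opens the five-membered ketone between C4 and C20, moves the C4a hydrogen to C20 and bonds C4 to C4a. One isomerisation thus gives the six-membered ring, the methyl group and a C4 ketone. The derived C4 cation, para to the C7 methoxy group, then accepts the complete side chain from a chiral allenylsilane.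

Key step: step 4

Remark (numbering): ring B holds C1 (bears methyl C20), C2, C3 and C4 (bears the side chain). Ring A holds C4a, C5 (H), C6 (CO2Me), C7 (OMe), C8 (OH) and C8a. The side chain is C11 (methyl C18), C12, C13, C14, C15 (methyl C17), C16 (OH).
Assumption: 11 and 13 are bought as single enantiomers.

Step 1
Reactants: 1 2-bromo-6-methoxyphenol
Product: 2 1-bromo-3-methoxy-2-(propan-2-yloxy)benzene
Conditions: 2-bromopropane, K2CO3, DMF, 60 °C
Reagents that add atoms: 2-bromopropane CC(C)Br
Why: Williamson ether synthesis of the phenoxide in a dipolar aprotic solvent, the isopropyl ether being chosen because it should survive hot rhodium catalysis, Lewis acid, hydrogenation and butyllithium.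

Step 2
Reactants: 2 1-bromo-3-methoxy-2-(propan-2-yloxy)benzene
Product: 4 [3-methoxy-2-(propan-2-yloxy)phenyl]boronic acid, via aryllithium 3 (not isolated)
Conditions: n-BuLi, THF, −78 °C; B(OiPr)3, −78 °C to rt; 1 M HCl
Reagents that add atoms: triisopropyl borate CC(C)OB(OC(C)C)OC(C)C; water O
Why: Bromine–lithium exchange outruns any ring deprotonation at −78 °C, and the aryllithium is trapped by the borate ester (borylation of an organolithium) before hydrolysis to the boronic acid.

Step 3
Reactants: 4 [3-methoxy-2-(propan-2-yloxy)phenyl]boronic acid; 5 cyclopent-2-en-1-one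
Product: 6 (3S)-3-[3-methoxy-2-(propan-2-yloxy)phenyl]cyclopentan-1-one
Conditions: [Rh(OH)((S)-BINAP)]2 (3 mol % Rh), dioxane/H2O 10:1, 35 °C
Reagents that add atoms: none
Why: Hayashi–Miyaura asymmetric conjugate addition, in which the aryl–rhodium species bearing (S)-BINAP inserts one enantiotopic face of the enone and should set the benzylic stereocentre (future C1) as S, the sense established for arylboronic acids and cyclopentenone.

Step 4
Reactants: 6 (3S)-3-[3-methoxy-2-(propan-2-yloxy)phenyl]cyclopentan-1-one
Product: 9 (4R)-6-methoxy-4-methyl-5-(propan-2-yloxy)-3,4-dihydronaphthalen-1(2H)-one, via cyclopentanone ketimine 7 (not isolated), via tetralone ketimine 8 (not isolated)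
Conditions: [Rh(C2H4)2Cl]2 (5 mol %), IMes (1,3-dimesitylimidazol-2-ylidene, 10 mol %), 2-aminopyridine (1 equiv), TsOH·H2O (20 mol %), 1,4-dioxane, 150 °C, sealed tube
Reagents that add atoms: none
Why: Ketone 6 condenses reversibly with 2-aminopyridine to ketimine 7, whose pyridine nitrogen guides monovalent rhodium into the C4–C20 bond of the five-membered ring (oxidative addition to a six-membered rhodacycle of trivalent rhodium). The alkyl–rhodium carbon C20 then takes up the ortho hydrogen of ring A (C4a–H activation) and becomes the C1 methyl group; this leaves a seven-membered aryl–rhodium–imidoyl metallacycle, C–C reductive elimination closes ring B as a six-membered carbocycle through the new C4–C4a bond, and hydrolysis of ketimine 8 returns the amine. The closest known reaction type is the rhodium/N-heterocyclic carbene/aminopyridine-catalysed isomerisation of 3-arylcyclopentanones to 4-methyl-1-tetralones. No stereocentre is created, because none of the bonds at C1 changes, so the configuration from step 3 is carried over and the descriptor changes from S to R only through the priority rules. The step must cleave the ketone bond on the aryl-bearing side and use a single C–H site: insertion is reversible and only the proximal rhodacycle can reach an aryl C–H bond, while the second ortho position of ring A is blocked by the isopropoxy group. Relief of cyclopentanone strain and conjugation of the new ketone with the p-methoxyaryl ring supply the driving force.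

Step 5
Reactants: 9 (4R)-6-methoxy-4-methyl-5-(propan-2-yloxy)-3,4-dihydronaphthalen-1(2H)-one
Product: 10 (4R)-6-methoxy-4-methyl-5-(propan-2-yloxy)-1,2,3,4-tetrahydronaphthalen-1-ol (carbinol epimers)
Conditions: NaBH4, MeOH/THF, 0 °C to rt
Reagents that add atoms: none
Why: Borohydride reduction of the aryl ketone, where the new carbinol centre need not be controlled because both epimers ionise to the same C4 cation in step 9.

Step 6
Reactants: 11 (R)-3-bromo-2-methylpropan-1-ol
Product: 12 [(2R)-3-bromo-2-methylpropoxy](tert-butyl)dimethylsilane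
Conditions: TBSCl, imidazole, CH2Cl2, 0 °C to rt
Reagents that add atoms: tert-butyldimethylsilyl chloride CC(C)(C)[Si](C)(C)Cl
Why: Imidazole-promoted O-silylation of the primary alcohol leaves the bromide and the chiral-pool stereocentre (future C15) untouched.

Step 7
Reactants: 13 (R)-4-(trimethylsilyl)but-3-yn-2-ol
Product: 14 (R)-4-(trimethylsilyl)but-3-yn-2-yl methanesulfonate
Conditions: MsCl, Et3N, CH2Cl2, −78 to 0 °C
Reagents that add atoms: methanesulfonyl chloride CS(=O)(=O)Cl
Why: Sulfonylation takes place at oxygen, so the configuration of the propargylic carbinol carbon is retained.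

Step 8
Reactants: 12 [(2R)-3-bromo-2-methylpropoxy](tert-butyl)dimethylsilane; 14 (R)-4-(trimethylsilyl)but-3-yn-2-yl methanesulfonate
Product: 16 tert-butyl(dimethyl){[(2S)-2-methyl-4-(trimethylsilyl)hepta-4,5-dien-1-yl]oxy}silane with Ra allene axis, via Grignard reagent 15 (not isolated)
Conditions: 12, Mg, THF, 40 °C; then CuBr·SMe2 (10 mol %), LiBr, 14, THF, −78 to 0 °C
Reagents that add atoms: none
Why: Copper-catalysed anti-SN2′ displacement of a propargylic mesylate by a Grignard reagent, in which carbon attacks the silyl-bearing alkyne terminus opposite to the leaving group, so the central chirality of 14 becomes the Ra axis of the allenylsilane.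

Step 9
Reactants: 10 (4R)-6-methoxy-4-methyl-5-(propan-2-yloxy)-1,2,3,4-tetrahydronaphthalen-1-ol (carbinol epimers); 16 allenylsilane
Product: 17 tert-butyl({(2S,6R)-6-[(1S,4R)-6-methoxy-4-methyl-5-(propan-2-yloxy)-1,2,3,4-tetrahydronaphthalen-1-yl]-2-methylhept-4-yn-1-yl}oxy)dimethylsilane
Conditions: Bi(OTf)3 (5 mol %), CH2Cl2/MeNO2, −20 °C
Reagents that add atoms: none
Why: Lewis-acid-catalysed SN1 substitution of a p-methoxybenzylic alcohol by an allenylsilane (anti-SE2′ propargylation), in which the C1 methyl group, held pseudoaxial by the peri isopropoxy group, directs pseudoaxial attack to the opposite face of the planar C4 cation (1,4-trans, 4S), while attack at the allene terminus anti to silicon transfers the axis to C11 (R here, S after saturation, by priority change only) and loss of the silyl group leaves the C12–C13 alkyne.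

Step 10
Reactants: 17 alkyne
Product: 18 tert-butyl({(2S,6S)-6-[(1S,4R)-6-methoxy-4-methyl-5-(propan-2-yloxy)-1,2,3,4-tetrahydronaphthalen-1-yl]-2-methylheptyl}oxy)dimethylsilane
Conditions: H2 (1 atm), Pd/C, EtOAc, rt
Reagents that add atoms: none
Why: Heterogeneous hydrogenation saturates the dialkyl alkyne without touching the four stereocentres, the aryl ethers or, in ethyl acetate, the silyl ether.

Step 11
Reactants: 18 saturated silyl ether
Product: 20 methyl (5R,8S)-8-[(2S,6S)-7-{[tert-butyl(dimethyl)silyl]oxy}-6-methylheptan-2-yl]-3-methoxy-5-methyl-4-(propan-2-yloxy)-5,6,7,8-tetrahydronaphthalene-2-carboxylate, via C6 aryllithium 19 (not isolated)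
Conditions: n-BuLi, TMEDA, Et2O, 0 °C to rt; inverse addition to ClCO2Me, −78 °C
Reagents that add atoms: methyl chloroformate COC(=O)Cl
Why: Directed ortho-metalation, in which C6–H is the only aromatic hydrogen next to a coordinating alkoxy group (C7 OMe), so lithiation and acylation by the chloroformate should place the ester at C6 and not at C5.

Step 12
Reactants: 20 protected ester
Product: 21 methyl (5R,8S)-4-hydroxy-8-[(2S,6S)-7-hydroxy-6-methylheptan-2-yl]-3-methoxy-5-methyl-5,6,7,8-tetrahydronaphthalene-2-carboxylate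
Conditions: BCl3, CH2Cl2, −78 to −10 °C; then MeOH, rt
Reagents that add atoms: none
Why: Lewis-acid dealkylation, in which boron trichloride cleaves aryl isopropyl ethers by an ionising pathway faster than aryl methyl ethers, and the hydrogen chloride formed on the methanol quench removes the primary silyl ether, which should give the target.

Compound list
1 | 2-bromo-6-methoxyphenol | COc1cccc(Br)c1O | starting material
2 | 1-bromo-3-methoxy-2-(propan-2-yloxy)benzene | COc1cccc(Br)c1OC(C)C | intermediate
3 | [3-methoxy-2-(propan-2-yloxy)phenyl]lithium | COc1cccc([Li])c1OC(C)C | intermediate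
4 | [3-methoxy-2-(propan-2-yloxy)phenyl]boronic acid | COc1cccc(B(O)O)c1OC(C)C | intermediate
5 | cyclopent-2-en-1-one | O=C1C=CCC1 | starting material
6 | (3S)-3-[3-methoxy-2-(propan-2-yloxy)phenyl]cyclopentan-1-one | O=C1CC[C@H](c2cccc(OC)c2OC(C)C)C1 | intermediate
7 | N-(pyridin-2-yl) ketimine of 6 | COc1cccc([C@H]2CCC(=Nc3ccccn3)C2)c1OC(C)C | intermediate
8 | N-(pyridin-2-yl) ketimine of 9 | COc1ccc2c(c1OC(C)C)[C@H](C)CCC2=Nc1ccccn1 | intermediate
9 | (4R)-6-methoxy-4-methyl-5-(propan-2-yloxy)-3,4-dihydronaphthalen-1(2H)-one | COc1ccc2c(c1OC(C)C)[C@H](C)CCC2=O | intermediate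
10 | (4R)-6-methoxy-4-methyl-5-(propan-2-yloxy)-1,2,3,4-tetrahydronaphthalen-1-ol, both carbinol epimers | COc1ccc2c(c1OC(C)C)[C@H](C)CCC2O | intermediate
11 | (R)-3-bromo-2-methylpropan-1-ol | BrC[C@H](C)CO | starting material
12 | [(2R)-3-bromo-2-methylpropoxy](tert-butyl)dimethylsilane | BrC[C@H](C)CO[Si](C)(C)C(C)(C)C | intermediate
13 | (R)-4-(trimethylsilyl)but-3-yn-2-ol | C[C@@H](O)C#C[Si](C)(C)C | starting material
14 | (R)-4-(trimethylsilyl)but-3-yn-2-yl methanesulfonate | C[C@@H](OS(C)(=O)=O)C#C[Si](C)(C)C | intermediate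
15 | bromo[(2R)-3-{[tert-butyl(dimethyl)silyl]oxy}-2-methylpropyl]magnesium | Br[Mg]C[C@H](C)CO[Si](C)(C)C(C)(C)C | intermediate
16 | tert-butyl(dimethyl){[(2S)-2-methyl-4-(trimethylsilyl)hepta-4,5-dien-1-yl]oxy}silane, allene axis Ra | [H]C(C)=[C@]=C([Si](C)(C)C)C[C@H](C)CO[Si](C)(C)C(C)(C)C | intermediate
17 | tert-butyl({(2S,6R)-6-[(1S,4R)-6-methoxy-4-methyl-5-(propan-2-yloxy)-1,2,3,4-tetrahydronaphthalen-1-yl]-2-methylhept-4-yn-1-yl}oxy)dimethylsilane | COc1ccc2c(c1OC(C)C)[C@H](C)CC[C@H]2[C@@H](C)C#CC[C@H](C)CO[Si](C)(C)C(C)(C)C | intermediate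
18 | tert-butyl({(2S,6S)-6-[(1S,4R)-6-methoxy-4-methyl-5-(propan-2-yloxy)-1,2,3,4-tetrahydronaphthalen-1-yl]-2-methylheptyl}oxy)dimethylsilane | COc1ccc2c(c1OC(C)C)[C@H](C)CC[C@H]2[C@@H](C)CCC[C@H](C)CO[Si](C)(C)C(C)(C)C | intermediate
19 | C6-lithio derivative of 18 | COc1c([Li])cc2c(c1OC(C)C)[C@H](C)CC[C@H]2[C@@H](C)CCC[C@H](C)CO[Si](C)(C)C(C)(C)C | intermediate
20 | methyl (5R,8S)-8-[(2S,6S)-7-{[tert-butyl(dimethyl)silyl]oxy}-6-methylheptan-2-yl]-3-methoxy-5-methyl-4-(propan-2-yloxy)-5,6,7,8-tetrahydronaphthalene-2-carboxylate | COC(=O)c1cc2c(c(OC(C)C)c1OC)[C@H](C)CC[C@H]2[C@@H](C)CCC[C@H](C)CO[Si](C)(C)C(C)(C)C | intermediate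
21 | methyl (5R,8S)-4-hydroxy-8-[(2S,6S)-7-hydroxy-6-methylheptan-2-yl]-3-methoxy-5-methyl-5,6,7,8-tetrahydronaphthalene-2-carboxylate | COC(=O)c1cc2c(c(O)c1OC)[C@H](C)CC[C@H]2[C@@H](C)CCC[C@H](C)CO | target

Total step count: 12. Longest linear sequence: 9 (steps 1–5 and 9–12).

Steps most likely to fail

1. Step 4.
- **What may go wrong:** The ortho isopropoxy group crowds the ketimine–rhodium chelate, so insertion into the ring bond may be slower than catalyst decay. β-Hydride loss from the alkylrhodium could also erode C1.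
- **Fallback, from 4 back to 9:** Ring B is still made from a five-membered ring, but by a one-carbon radical enlargement.
  - Hayashi–Miyaura addition of 4 to methyl (E)-but-2-enoate, with the BINAP antipode that delivers the R ester, should give methyl (3R)-3-[3-methoxy-2-(propan-2-yloxy)phenyl]butanoate F1.
  - LiOH gives (3R)-3-[3-methoxy-2-(propan-2-yloxy)phenyl]butanoic acid F2.
  - Trifluoroacetic anhydride closes, para to the methoxy group, (3R)-5-methoxy-3-methyl-4-(propan-2-yloxy)-2,3-dihydro-1H-inden-1-one F3 (Friedel–Crafts acylation).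
  - TMSOTf/Et3N gives the indenyl trimethylsilyl enol ether F4.
  - Et2Zn/CH2I2 (Simmons–Smith) gives the siloxycyclopropane F5.
  - K2CO3/MeOH frees the bicyclic cyclopropanol F6.
  - Oxidation with Mn(pic)3 in the presence of Bu3SnH opens the shared cyclopropane bond to the ring-enlarged β-keto radical, which is reduced to 9.

2. Step 9.
- **What may go wrong:** Proton loss from the C4 cation to the dihydronaphthalene may outrun capture by the hindered allenylsilane. The β-silyl vinyl cation may be intercepted by ring A before desilylation, and acid may protodesilylate the allene.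
- **Fallback, from 10 back to 18:** A more nucleophilic π-donor is used, and the chain is completed by metathesis instead.
  - (S,E)-Trimethyl(pent-3-en-2-yl)silane under the same acid catalysis (Hosomi–Sakurai type, anti-SE2′) should give (1S,4R)-6-methoxy-4-methyl-1-[(2S,3E)-pent-3-en-2-yl]-5-(propan-2-yloxy)-1,2,3,4-tetrahydronaphthalene F7.
  - Cross metathesis with tert-butyl(dimethyl){[(2S)-2-methylpent-4-en-1-yl]oxy}silane (second-generation Hoveyda–Grubbs catalyst) gives the (E)-hept-4-enyl silyl ether F8.
  - Hydrogenation (H2, Pd/C) gives 18.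

3. Step 12.
- **What may go wrong:** Chelation of boron between the ester carbonyl and the C7 oxygen may cause loss of the C7 methyl ether alongside the isopropyl group.
- **Fallback, from 18 to 21:** The Lewis acid is used before the ester exists, and the synthesis finishes under mild Brønsted acid.
  - BCl3 then MeOH on 18 gives (5S,8R)-5-[(2S,6S)-7-hydroxy-6-methylheptan-2-yl]-2-methoxy-8-methyl-5,6,7,8-tetrahydronaphthalen-1-ol F9.
  - MOMCl/iPr2NEt gives its bis(methoxymethyl) ether F10.
  - n-BuLi/TMEDA then ClCO2Me (lithiation again only next to the C7 methoxy group) gives the bis(methoxymethyl) ether of 21 F11.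
  - HCl in MeOH gives 21.

Further compounds
F1 | step 4 | methyl (3R)-3-[3-methoxy-2-(propan-2-yloxy)phenyl]butanoate | COc1cccc([C@H](C)CC(=O)OC)c1OC(C)C
F2 | step 4 | (3R)-3-[3-methoxy-2-(propan-2-yloxy)phenyl]butanoic acid | COc1cccc([C@H](C)CC(=O)O)c1OC(C)C
F3 | step 4 | (3R)-5-methoxy-3-methyl-4-(propan-2-yloxy)-2,3-dihydro-1H-inden-1-one | COc1ccc2c(c1OC(C)C)[C@H](C)CC2=O
F4 | step 4 | {[(1R)-6-methoxy-1-methyl-7-(propan-2-yloxy)-1H-inden-3-yl]oxy}trimethylsilane | COc1ccc2c(c1OC(C)C)[C@H](C)C=C2O[Si](C)(C)C
F5 | step 4 | siloxycyclopropane from methylene transfer to the enol ether double bond of F4 | COc1ccc2c(c1OC(C)C)[C@H](C)C1CC12O[Si](C)(C)C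
F6 | step 4 | bicyclic cyclopropanol from desilylation of F5 | COc1ccc2c(c1OC(C)C)[C@H](C)C1CC12O
F7 | step 9 | (1S,4R)-6-methoxy-4-methyl-1-[(2S,3E)-pent-3-en-2-yl]-5-(propan-2-yloxy)-1,2,3,4-tetrahydronaphthalene | COc1ccc2c(c1OC(C)C)[C@H](C)CC[C@H]2[C@@H](C)/C=C/C
F8 | step 9 | tert-butyl({(2S,4E,6S)-6-[(1S,4R)-6-methoxy-4-methyl-5-(propan-2-yloxy)-1,2,3,4-tetrahydronaphthalen-1-yl]-2-methylhept-4-en-1-yl}oxy)dimethylsilane | COc1ccc2c(c1OC(C)C)[C@H](C)CC[C@H]2[C@@H](C)/C=C/C[C@H](C)CO[Si](C)(C)C(C)(C)C
F9 | step 12 | (5S,8R)-5-[(2S,6S)-7-hydroxy-6-methylheptan-2-yl]-2-methoxy-8-methyl-5,6,7,8-tetrahydronaphthalen-1-ol | COc1ccc2c(c1O)[C@H](C)CC[C@H]2[C@@H](C)CCC[C@H](C)CO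
F10 | step 12 | bis(methoxymethyl) ether of F9 | COc1ccc2c(c1OCOC)[C@H](C)CC[C@H]2[C@@H](C)CCC[C@H](C)COCOC
F11 | step 12 | bis(methoxymethyl) ether of 21 | COC(=O)c1cc2c(c(OCOC)c1OC)[C@H](C)CC[C@H]2[C@@H](C)CCC[C@H](C)COCOC
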